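## Analysis of the target

The target 39 is a depsidone. Ring A carries, in order, OMe (a1), H (a2), CH3 (a3), the ester carbonyl (a4), the diaryl ether oxygen (a5) and CH2OH (a6). The hexasubstituted ring B carries the ether oxygen (b1), the ester oxygen (b2), CH3 (b3), a free OH (b4), the lactone carbonyl (b5) and the lactol carbon (b6). The a5–O–b1 ether and the a4–C(=O)–O–b2 ester close the seven-membered ring C, and b5–C(=O)–O–CH(OH)–b6 is the five-membered ring D, a 3-hydroxyphthalide. The only stereocentre is the lactol carbon of ring D, (R)-configured, bearing H, OH, the ring oxygen and b6; it has no second centre to relate to, so its configuration must come from a reagent or catalyst. That carbon is the closed tautomer of an ortho-formyl benzoic acid, so anything that opens ring D (alkoxide, hydroxide, nucleophilic or strongly acidic media) erases it; the aryl ester of ring C is also labile to alkoxides and the benzylic CH2OH to hydrogenolysis. The difficulties are a fully substituted ring B, a diaryl ether with four ortho substituents, and an acetal-type stereocentre that cannot be set on a freely equilibrating lactol. The plan rests on the ring D oxygen lying between the lactone carbonyl carbon (on b5) and the CH(OH) carbon (on b6): removing it joins these two carbons into a four-membered ketone fused to ring B, where the future lactol carbon is an ordinary, non-enolisable silyloxy carbinol carbon.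

## Retrosynthetic reasoning

39 is traced back to silyl acetal 38 by cutting only the O–Si bond. The lactol must be the last thing released, because only as a silyl acetal is this carbon configurationally fixed; the forward step must break Si–O without ever forming the lactol alkoxide.

38 comes from aldehyde 37 (C=O reduction), and 37 from seco acid 36 by cutting the ring C ester bond a4–C(=O)–O–b2. The ester is cut before the ether because, once the ether holds the rings together, lactonisation is a proximity-driven seven-membered closure. The CH2OH is carried as a formyl group because that group is needed one step earlier as an activator. 36 comes from tribenzyl compound 35 by hydrogenolysis of all three benzyl groups at once.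

35 is cut at the a5–O bond into phenol 26 and fluoroarene 34. The cut is made on the ring A side because a5 sits between two acceptors (formyl at a6, ester at a4), which is the pattern for nucleophilic aromatic substitution; ring B is electron-rich and can only be the nucleophile. The forward step must join two di-ortho-substituted partners without disturbing the silyl acetal next to the phenoxide.

26 comes from MOM ether 24, and 24 from benzocyclobutenone 21 and hydrogen peroxide 22 by removing the ring D oxygen. This is the central disconnection: it converts an acetal stereocentre, which has no reliable asymmetric construction, into a carbinol stereocentre, which has. The forward step must insert oxygen on the sp3 side of the ketone with retention.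

21 is cut at the b5–C(=O) bond to bromo amide 18. Aryl anion attack on an N-methoxy-N-methyl amide gives a stable tetrahedral adduct, so the strained ketone appears only on quench, and the bromine goes onto the last free position of ring B.

18 leads back through silyl ether 16 and hydroxy amide 14 to hydroxy ester 12, and 12 to keto ester 11, where the stereocentre is created by catalytic asymmetric reduction of an aryl α-keto ester. The amide is made before silylation so that the α-hydrogen is shielded by the adjacent alkoxide during amidation. A triisopropylsilyl group is chosen over a smaller one because this oxygen later sits beside a phenoxide and in the presence of fluoride ion.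

11 is cut at the b6–carbon bond into MOM ether 8 and diethyl oxalate 9; the MOM ether is the strongest ortho director on the ring and its only free ortho position is b6. 8 comes from phenol 6, which comes from aldehyde 3 by exchanging formyl for hydroxyl. 3 is the dibenzyl ether of 1, which already holds the b2, b3 and b4 substituents in place.

34 is cut at the a4–carbonyl bond to bromide 31 plus carbon monoxide 32 and benzyl alcohol 33. 31 comes from aldehyde 30 by bromination para to OMe, and 30 from fluoroarene 27 by formylation at the carbon between F and OMe.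

## Alternatives that were turned down

Alternative 1: Here both carbon substituents of ring B (the b5 carbonyl and the b6 formyl) are attached to the aryl carbamate A2 by directed metalation. Lithiation next to the carbamate triggers the anionic ortho-Fries shift of the carbamoyl group to b5; a second lithiation between the new amide and the MOM ether is quenched with a formamide to give formyl amide A1 in one pot. In its favour, two C–C bonds are made in one operation with regiochemistry fixed by the directing groups, and ring B is reached in fewer steps than in the chosen route, so on step count to ring B it is the stronger plan. Against it, A1 is achiral, and ring D would form by spontaneous ring–chain closure, which gives the racemic lactol; nothing in A1 offers a handle for asymmetric induction. The second lithiation also has to take place on a phenoxide-bearing dianion, and the hindered tertiary amide must be cleaved later. The chosen route spends more steps but carries the lactol carbon as a fixed carbinol centre from 12 onwards.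

Alternative 2: Here the b2–O ester bond of ring C is made by C–H oxidation of seco acid A4, in which b2 still carries hydrogen and the b4 phenol is para to the ether. A hypervalent iodine oxidant converts the phenol into a quinoid cation, the ring A carboxylate adds, and re-aromatisation gives depsidone A3. In its favour, the b2 oxygen need not be carried through the synthesis, ring B is simpler, and ring C closes under non-basic conditions; on economy for ring C it is the stronger plan. Against it, b2 is meta to the phenol being oxidised, and the cation is electrophilic at b1, b3 and b5, so the carboxylate would be expected to add at b1 to give a spiro ketal lactone; reaching b2 would need a further acyloxy shift. A3 also holds the lactol as a racemic ethyl acetal, whose removal needs acid that scrambles the centre anyway. The chosen route closes ring C by two conventional C–O bond formations with no regiochemical ambiguity and addresses the stereocentre.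

Alternative 3: Here ring B itself is assembled from silyloxyfuran A6 and alkynoate A7. A Diels–Alder addition joins the silyloxy-bearing furan carbon to the ester-bearing alkyne carbon and the unsubstituted furan carbon to the acetal-bearing alkyne carbon; opening of the oxygen bridge then gives phenol A5. In its favour, the full substitution pattern of ring B follows from the connectivity of two small components, the polarity match is the normal one, and the b1 hydroxyl emerges free and distinct from the other two oxygens; for building ring B it is the more elegant plan. Against it, A6 is a sensitive tetrasubstituted silyl ketene acetal, the disubstituted alkyne is a sluggish dienophile, and A5 again carries b6 at the aldehyde oxidation level as an achiral acetal, leading to the racemic lactol. The chosen route builds ring B by classical aromatic substitution, which is longer, but it is the only plan of the four in which the configuration of the lactol carbon is set and then carried through.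

Key step: step 10

Assumption: the closed (R)-lactol of 39 is taken to persist configurationally under neutral to weakly acidic, aprotic conditions (ring–chain tautomerism being its only racemisation path), so it is released only in the last step.

Assumption: the ligand enantiomer in step 5 is chosen to deliver the drawn configuration, and the sense of induction would be confirmed on 12 (Mosher ester analysis) before material is carried on.

## Route

Step 1
Reactants: 1 2,4-dihydroxy-3-methylbenzaldehyde; 2 benzyl bromide
Product: 3 2,4-bis(benzyloxy)-3-methylbenzaldehyde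
Conditions: BnBr (2.5 equiv), K2CO3, KI (cat.), DMF, 60 °C
Reagents that add atoms: benzyl bromide, BrCc1ccccc1
Why: Williamson ether synthesis; the hydrogen-bonded, hindered 2-OH needs heat and iodide catalysis, and the aldehyde is untouched.

Step 2
Reactants: 3 2,4-bis(benzyloxy)-3-methylbenzaldehyde; 4 3-chloroperoxybenzoic acid
Product: 6 2,4-bis(benzyloxy)-3-methylphenol, via aryl formate 5 (not isolated)
Conditions: mCPBA, CH2Cl2, 0 °C → rt; then K2CO3 (cat.), MeOH, rt
Reagents that add atoms: 3-chloroperoxybenzoic acid, OOC(=O)c1cccc(Cl)c1
Why: Baeyer–Villiger (Dakin-type) oxidation of an electron-rich benzaldehyde: the aryl group with ortho- and para-benzyloxy donors migrates to oxygen to give formate 5, which methanol cleaves; a peracid is used because the alkaline-peroxide Dakin reaction needs a free ortho- or para-hydroxyl, which 3 lacks.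

Step 3
Reactants: 6 2,4-bis(benzyloxy)-3-methylphenol; 7 chloromethyl methyl ether
Product: 8 1,3-bis(benzyloxy)-4-(methoxymethoxy)-2-methylbenzene
Conditions: MOMCl, i-Pr2NEt, CH2Cl2, 0 °C → rt
Reagents that add atoms: chloromethyl methyl ether, COCCl
Why: O-alkylation of the phenol by an α-chloro ether; the MOM ether is the strongest ortho-directing group on the ring and can later be removed without touching benzyl ethers.

Step 4
Reactants: 8 1,3-bis(benzyloxy)-4-(methoxymethoxy)-2-methylbenzene; 9 diethyl oxalate
Product: 11 ethyl 2-[3,5-bis(benzyloxy)-2-(methoxymethoxy)-4-methylphenyl]-2-oxoacetate, via aryllithium 10 (not isolated)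
Conditions: n-BuLi, TMEDA, THF, −40 → −10 °C; then cannulated into (CO2Et)2 (3 equiv), THF, −78 °C; aq. NH4Cl
Reagents that add atoms: diethyl oxalate, CCOC(=O)C(=O)OCC
Why: Directed ortho-metalation then acylation: the MOM ether directs lithiation to its only free ortho position (b6), the benzyl ethers being weaker directors, and inverse addition of 10 to excess oxalate at −78 °C stops at the α-keto ester because the tetrahedral adduct survives until quench.

Step 5
Reactants: 11 ethyl 2-[3,5-bis(benzyloxy)-2-(methoxymethoxy)-4-methylphenyl]-2-oxoacetate
Product: 12 ethyl (2S)-2-[3,5-bis(benzyloxy)-2-(methoxymethoxy)-4-methylphenyl]-2-hydroxyacetate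
Conditions: RuCl(TsDPEN)(p-cymene) (1 mol%, in the enantiomer that leads to the 2S alcohol), HCO2H/Et3N (5:2), DMF, 0 °C → rt
Reagents that add atoms: none
Why: Noyori–Ikariya asymmetric transfer hydrogenation of an aryl α-keto ester; hydride is delivered through the six-membered Ru–H/N–H transition state with the aryl group held against the η6-cymene ligand, which for the chosen TsDPEN enantiomer should give the (S)-carbinol (CO2Et outranks aryl in the CIP order), and formic acid makes the reduction irreversible.

Step 6
Reactants: 12 ethyl (2S)-2-[3,5-bis(benzyloxy)-2-(methoxymethoxy)-4-methylphenyl]-2-hydroxyacetate; 13 N,O-dimethylhydroxylamine hydrochloride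
Product: 14 (2S)-2-[3,5-bis(benzyloxy)-2-(methoxymethoxy)-4-methylphenyl]-2-hydroxy-N-methoxy-N-methylacetamide
Conditions: MeNH(OMe)·HCl, i-PrMgCl, THF, −20 → 0 °C
Reagents that add atoms: N,O-dimethylhydroxylamine hydrochloride, CNOC.Cl
Why: Weinreb amide formation by attack of the chloromagnesium amide on the ester; it is done on the free alcohol so that the substrate reacts as its magnesium alkoxide, which blocks removal of the benzylic α-hydrogen and so protects the new stereocentre.

Step 7
Reactants: 14 (2S)-2-[3,5-bis(benzyloxy)-2-(methoxymethoxy)-4-methylphenyl]-2-hydroxy-N-methoxy-N-methylacetamide; 15 triisopropylsilyl trifluoromethanesulfonate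
Product: 16 (2S)-2-[3,5-bis(benzyloxy)-2-(methoxymethoxy)-4-methylphenyl]-N-methoxy-N-methyl-2-[(triisopropylsilyl)oxy]acetamide
Conditions: TIPSOTf, 2,6-lutidine, CH2Cl2, −40 → 0 °C
Reagents that add atoms: triisopropylsilyl trifluoromethanesulfonate, CC(C)[Si](C(C)C)(C(C)C)OS(=O)(=O)C(F)(F)F
Why: Silylation of a hindered secondary alcohol with a silyl triflate and a hindered pyridine base; the bulky TIPS group is chosen because this oxygen must later resist fluoride ion and transfer to a neighbouring phenoxide, and the short, cold, buffered reaction leaves the aryl MOM ether intact.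

Step 8
Reactants: 16 (2S)-2-[3,5-bis(benzyloxy)-2-(methoxymethoxy)-4-methylphenyl]-N-methoxy-N-methyl-2-[(triisopropylsilyl)oxy]acetamide; 17 N-bromosuccinimide
Product: 18 (2S)-2-[3,5-bis(benzyloxy)-2-bromo-6-(methoxymethoxy)-4-methylphenyl]-N-methoxy-N-methyl-2-[(triisopropylsilyl)oxy]acetamide
Conditions: NBS, NaHCO3, MeCN, 0 °C, dark
Reagents that add atoms: N-bromosuccinimide, O=C1CCC(=O)N1Br
Why: Electrophilic aromatic bromination at the only free ring position (b5), which is ortho to one benzyloxy group and para to the other; bicarbonate scavenges HBr so the MOM and silyl ethers survive.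

Step 9
Reactants: 18 (2S)-2-[3,5-bis(benzyloxy)-2-bromo-6-(methoxymethoxy)-4-methylphenyl]-N-methoxy-N-methyl-2-[(triisopropylsilyl)oxy]acetamide
Product: 21 (8S)-3,5-bis(benzyloxy)-2-(methoxymethoxy)-4-methyl-8-[(triisopropylsilyl)oxy]bicyclo[4.2.0]octa-1,3,5-trien-7-one, via aryllithium 19 (not isolated), via tetrahedral lithium alkoxide 20 (not isolated)
Conditions: t-BuLi (2.1 equiv), THF, −100 → −78 °C; AcOH, THF, −78 °C
Reagents that add atoms: none
Why: Parham cyclisation: bromine–lithium exchange outruns deprotonation and amide addition at −100 °C, and 19 adds 4-exo-trig to the Weinreb amide to give chelated adduct 20, which releases the ketone only on acidic quench; the stereocentre is not a reacting centre, and 21 cannot epimerise because its enolate would be a benzocyclobutadiene.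

Step 10
Reactants: 21 (8S)-3,5-bis(benzyloxy)-2-(methoxymethoxy)-4-methyl-8-[(triisopropylsilyl)oxy]bicyclo[4.2.0]octa-1,3,5-trien-7-one; 22 hydrogen peroxide
Product: 24 (3S)-5,7-bis(benzyloxy)-4-(methoxymethoxy)-6-methyl-3-[(triisopropylsilyl)oxy]isobenzofuran-1(3H)-one, via hydroperoxy hemiketal 23 (not isolated)
Conditions: 30% aq. H2O2 (3 equiv), K2CO3 (0.3 equiv), THF/H2O, 0 °C; aq. Na2S2O3, pH 7 buffer
Reagents that add atoms: hydrogen peroxide, OO
Why: This is a Baeyer–Villiger oxidation of a cyclobutanone, the closest known reaction type being the conversion of α-oxygenated cyclobutanones into γ-lactones by hydrogen peroxide with migration of the oxygen-bearing carbon. Hydroperoxide adds to the strained carbonyl of 21 to give hemiketal 23, and in its Criegee-type rearrangement the C–C bond antiperiplanar to the O–O bond shifts to oxygen as hydroxide leaves, driven by release of four-ring strain. Ring D is therefore closed by a 1,2-shift ring expansion from four to five members, not by a cyclisation, and both C–O bonds of the lactone oxygen are formed (O–C(=O) in the addition, O–CH in the shift). No stereocentre is created: the migrating carbon moves with retention, so (S) in 21 becomes (S) in 24, which is the spatial arrangement of (R) in 39 (the descriptor changes at the end only because OSi outranks the ring oxygen whereas the ring oxygen outranks OH). The selectivity needed is migration of the silyloxy-bearing sp3 carbon and not of aryl carbon b5, which would give a benzofuran-2-one; the oxygen lone pair and the benzylic position stabilise the electron-poor migrating carbon, whereas the aryl carbon, locked in the plane of the fused ring, cannot offer its π system to the breaking O–O bond. Only a substoichiometric weak base is used, because stoichiometric hydroxide would cleave the strained ketone and open the lactone of 24, whose hemiacetal oxygen would then be expelled and the stereocentre lost. The benzyl, MOM and silyl ethers are inert to cold hydrogen peroxide.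

Step 11
Reactants: 24 (3S)-5,7-bis(benzyloxy)-4-(methoxymethoxy)-6-methyl-3-[(triisopropylsilyl)oxy]isobenzofuran-1(3H)-one
Product: 26 (3S)-5,7-bis(benzyloxy)-4-hydroxy-6-methyl-3-[(triisopropylsilyl)oxy]isobenzofuran-1(3H)-one, via aryl trimethylsilyl ether 25 (not isolated)
Conditions: TMSOTf, 2,2'-bipyridyl, CH2Cl2, 0 °C; then H2O, rt
Reagents that add atoms: none
Why: Lewis-acid cleavage of an aryl methoxymethyl ether: the silyl triflate–bipyridyl pair activates the acetal oxygen and gives aryl silyl ether 25 and a pyridinium salt, both hydrolysed on adding water; the medium is aprotic and buffered, so the silyl acetal of ring D is neither solvolysed nor ionised and the benzyl ethers stay.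

Step 12
Reactants: 27 1-fluoro-3-methoxy-5-methylbenzene; 28 N,N-dimethylformamide
Product: 30 2-fluoro-6-methoxy-4-methylbenzaldehyde, via aryllithium 29 (not isolated)
Conditions: n-BuLi, THF, −78 °C; DMF, −78 °C; aq. HCl
Reagents that add atoms: N,N-dimethylformamide, CN(C)C=O
Why: Directed ortho-lithiation and formylation: the hydrogen between fluorine and methoxy is the most acidic on the ring, and the ortho-fluoro aryllithium 29 does not lose LiF to a benzyne at −78 °C.

Step 13
Reactants: 30 2-fluoro-6-methoxy-4-methylbenzaldehyde; 17 N-bromosuccinimide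
Product: 31 3-bromo-2-fluoro-6-methoxy-4-methylbenzaldehyde
Conditions: NBS, TFA (cat.), MeCN, rt
Reagents that add atoms: N-bromosuccinimide, O=C1CCC(=O)N1Br
Why: Electrophilic aromatic bromination para to the methoxy group, its strongest directing position, which is also meta to the formyl group and the less hindered of the two free positions (flanked by F and CH3).

Step 14
Reactants: 31 3-bromo-2-fluoro-6-methoxy-4-methylbenzaldehyde; 32 carbon monoxide; 33 benzyl alcohol
Product: 34 benzyl 2-fluoro-3-formyl-4-methoxy-6-methylbenzoate
Conditions: CO (1 atm), BnOH, Pd(OAc)2 (5 mol%), Xantphos, Et3N, toluene, 90 °C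
Reagents that add atoms: carbon monoxide, [C-]#[O+]; benzyl alcohol, OCc1ccccc1
Why: Palladium-catalysed alkoxycarbonylation (oxidative addition to zerovalent palladium, CO insertion, alcoholysis of the acyl complex); the wide-bite-angle diphosphine suits hindered aryl bromides at atmospheric pressure, and the amine base is too weak to form benzyl oxide, so the activated fluoride is kept.

Step 15
Reactants: 26 (3S)-5,7-bis(benzyloxy)-4-hydroxy-6-methyl-3-[(triisopropylsilyl)oxy]isobenzofuran-1(3H)-one; 34 benzyl 2-fluoro-3-formyl-4-methoxy-6-methylbenzoate
Product: 35 benzyl 2-({(3S)-5,7-bis(benzyloxy)-6-methyl-1-oxo-3-[(triisopropylsilyl)oxy]-1,3-dihydroisobenzofuran-4-yl}oxy)-3-formyl-4-methoxy-6-methylbenzoate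
Conditions: K2CO3, 4 Å MS, DMF, 40 → 60 °C
Reagents that add atoms: benzyl 2-fluoro-3-formyl-4-methoxy-6-methylbenzoate, COc1cc(C)c(C(=O)OCc2ccccc2)c(F)c1C=O
Why: SNAr (addition–elimination): the fluorine of 34 is flanked by formyl and ester acceptors that stabilise the Meisenheimer intermediate, while OMe and CH3 are meta to the reacting carbon. The stereocentre is not a reacting centre, and the neighbouring phenoxide cannot expel the lactone carboxylate because that C–O bond lies in the arene plane (the reverse of a 5-endo-trig closure); TIPS resists transfer to the phenoxide and attack by the fluoride released, which precipitates as KF.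

Step 16
Reactants: 35 benzyl 2-({(3S)-5,7-bis(benzyloxy)-6-methyl-1-oxo-3-[(triisopropylsilyl)oxy]-1,3-dihydroisobenzofuran-4-yl}oxy)-3-formyl-4-methoxy-6-methylbenzoate
Product: 36 2-({(3S)-5,7-dihydroxy-6-methyl-1-oxo-3-[(triisopropylsilyl)oxy]-1,3-dihydroisobenzofuran-4-yl}oxy)-3-formyl-4-methoxy-6-methylbenzoic acid
Conditions: H2 (1 atm), 10% Pd/C, EtOAc, rt, stopped after uptake of 3 equiv H2
Reagents that add atoms: none
Why: Hydrogenolysis of two aryl benzyl ethers and one benzyl ester on palladium; in a non-protic solvent without acid these C–O bonds should cleave faster than a hindered, electron-rich 2,6-dioxygenated benzaldehyde is reduced.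

Step 17
Reactants: 36 2-({(3S)-5,7-dihydroxy-6-methyl-1-oxo-3-[(triisopropylsilyl)oxy]-1,3-dihydroisobenzofuran-4-yl}oxy)-3-formyl-4-methoxy-6-methylbenzoic acid
Product: 37 depsidone aldehyde: the compound 38 with CHO in place of CH2OH at a6 (ring C closed, b4 OH free, (S)-silyl acetal in ring D)
Conditions: EDC·HCl, DMAP (cat.), CH2Cl2 (high dilution), 0 °C → rt
Reagents that add atoms: none
Why: Carbodiimide (Steglich-type) lactonisation closing ring C by 7-exo-trig attack of the b2 hydroxyl on the activated acid; the diaryl ether holds the two groups side by side, and the b4 hydroxyl, hydrogen-bonded to the ring D carbonyl, cannot reach the acyl group.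

Step 18
Reactants: 37 depsidone aldehyde
Product: 38 depsidone alcohol: 39 carrying a triisopropylsilyl group on the lactol oxygen, (S) at the acetal carbon
Conditions: NaBH(OAc)3, AcOH, THF, rt
Reagents that add atoms: none
Why: Chemoselective hydride reduction of the aldehyde by an acyloxyborohydride, which is too weak to reduce the aryl ester of ring C or the lactone of ring D and, being non-basic, forms no alkoxide that could open ring C.

Step 19
Reactants: 38 depsidone alcohol
Product: 39 target, (R)-lactol
Conditions: HF·pyridine, pyridine, THF, 0 °C → rt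
Reagents that add atoms: none
Why: Fluoride-mediated Si–O cleavage in a pyridine-buffered, weakly acidic medium: only the Si–O bond breaks, so the four bonds of the stereocentre are untouched and the lactol oxygen is protonated as it is released, never present as the alkoxide that would open ring D; the primary alcohol, phenol and ring C ester are inert.

## Compound list

1 | 2,4-dihydroxy-3-methylbenzaldehyde | Cc1c(O)ccc(C=O)c1O | starting material
2 | benzyl bromide | BrCc1ccccc1 | starting material
3 | 2,4-bis(benzyloxy)-3-methylbenzaldehyde | O=Cc1ccc(OCc2ccccc2)c(C)c1OCc1ccccc1 | intermediate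
4 | 3-chloroperoxybenzoic acid | OOC(=O)c1cccc(Cl)c1 | starting material
5 | 2,4-bis(benzyloxy)-3-methylphenyl formate | O=COc1ccc(OCc2ccccc2)c(C)c1OCc1ccccc1 | intermediate (not isolated)
6 | 2,4-bis(benzyloxy)-3-methylphenol | Oc1ccc(OCc2ccccc2)c(C)c1OCc1ccccc1 | intermediate
7 | chloromethyl methyl ether | COCCl | starting material
8 | 1,3-bis(benzyloxy)-4-(methoxymethoxy)-2-methylbenzene | COCOc1ccc(OCc2ccccc2)c(C)c1OCc1ccccc1 | intermediate
9 | diethyl oxalate | CCOC(=O)C(=O)OCC | starting material
10 | [3,5-bis(benzyloxy)-2-(methoxymethoxy)-4-methylphenyl]lithium | COCOc1c([Li])cc(OCc2ccccc2)c(C)c1OCc1ccccc1 | intermediate (not isolated)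
11 | ethyl 2-[3,5-bis(benzyloxy)-2-(methoxymethoxy)-4-methylphenyl]-2-oxoacetate | CCOC(=O)C(=O)c1cc(OCc2ccccc2)c(C)c(OCc2ccccc2)c1OCOC | intermediate
12 | ethyl (2S)-2-[3,5-bis(benzyloxy)-2-(methoxymethoxy)-4-methylphenyl]-2-hydroxyacetate | CCOC(=O)[C@@H](O)c1cc(OCc2ccccc2)c(C)c(OCc2ccccc2)c1OCOC | intermediate
13 | N,O-dimethylhydroxylamine hydrochloride | CNOC.Cl | starting material
14 | (2S)-2-[3,5-bis(benzyloxy)-2-(methoxymethoxy)-4-methylphenyl]-2-hydroxy-N-methoxy-N-methylacetamide | CON(C)C(=O)[C@@H](O)c1cc(OCc2ccccc2)c(C)c(OCc2ccccc2)c1OCOC | intermediate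
15 | triisopropylsilyl trifluoromethanesulfonate | CC(C)[Si](C(C)C)(C(C)C)OS(=O)(=O)C(F)(F)F | starting material
16 | (2S)-2-[3,5-bis(benzyloxy)-2-(methoxymethoxy)-4-methylphenyl]-N-methoxy-N-methyl-2-[(triisopropylsilyl)oxy]acetamide | CON(C)C(=O)[C@@H](O[Si](C(C)C)(C(C)C)C(C)C)c1cc(OCc2ccccc2)c(C)c(OCc2ccccc2)c1OCOC | intermediate
17 | N-bromosuccinimide | O=C1CCC(=O)N1Br | starting material
18 | (2S)-2-[3,5-bis(benzyloxy)-2-bromo-6-(methoxymethoxy)-4-methylphenyl]-N-methoxy-N-methyl-2-[(triisopropylsilyl)oxy]acetamide | CON(C)C(=O)[C@@H](O[Si](C(C)C)(C(C)C)C(C)C)c1c(Br)c(OCc2ccccc2)c(C)c(OCc2ccccc2)c1OCOC | intermediate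
19 | aryllithium from 18 (Li in place of Br) | CON(C)C(=O)[C@@H](O[Si](C(C)C)(C(C)C)C(C)C)c1c([Li])c(OCc2ccccc2)c(C)c(OCc2ccccc2)c1OCOC | intermediate (not isolated)
20 | lithium alkoxide of the cyclic N-methoxy-N-methyl hemiaminal (tetrahedral adduct; hemiaminal carbon unassigned) | COCOc1c(OCc2ccccc2)c(C)c(OCc2ccccc2)c2c1[C@H](O[Si](C(C)C)(C(C)C)C(C)C)C2(O[Li])N(C)OC | intermediate (not isolated)
21 | (8S)-3,5-bis(benzyloxy)-2-(methoxymethoxy)-4-methyl-8-[(triisopropylsilyl)oxy]bicyclo[4.2.0]octa-1,3,5-trien-7-one | COCOc1c(OCc2ccccc2)c(C)c(OCc2ccccc2)c2c1[C@H](O[Si](C(C)C)(C(C)C)C(C)C)C2=O | intermediate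
22 | hydrogen peroxide | OO | starting material
23 | hydroperoxy hemiketal of 21 (hemiketal carbon unassigned) | COCOc1c(OCc2ccccc2)c(C)c(OCc2ccccc2)c2c1[C@H](O[Si](C(C)C)(C(C)C)C(C)C)C2(O)OO | intermediate (not isolated)
24 | (3S)-5,7-bis(benzyloxy)-4-(methoxymethoxy)-6-methyl-3-[(triisopropylsilyl)oxy]isobenzofuran-1(3H)-one | COCOc1c(OCc2ccccc2)c(C)c(OCc2ccccc2)c2c1[C@H](O[Si](C(C)C)(C(C)C)C(C)C)OC2=O | intermediate
25 | (3S)-5,7-bis(benzyloxy)-6-methyl-3-[(triisopropylsilyl)oxy]-4-[(trimethylsilyl)oxy]isobenzofuran-1(3H)-one | C[Si](C)(C)Oc1c(OCc2ccccc2)c(C)c(OCc2ccccc2)c2c1[C@H](O[Si](C(C)C)(C(C)C)C(C)C)OC2=O | intermediate (not isolated)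
26 | (3S)-5,7-bis(benzyloxy)-4-hydroxy-6-methyl-3-[(triisopropylsilyl)oxy]isobenzofuran-1(3H)-one | Oc1c(OCc2ccccc2)c(C)c(OCc2ccccc2)c2c1[C@H](O[Si](C(C)C)(C(C)C)C(C)C)OC2=O | intermediate
27 | 1-fluoro-3-methoxy-5-methylbenzene | COc1cc(C)cc(F)c1 | starting material
28 | N,N-dimethylformamide | CN(C)C=O | starting material
29 | (2-fluoro-6-methoxy-4-methylphenyl)lithium | COc1cc(C)cc(F)c1[Li] | intermediate (not isolated)
30 | 2-fluoro-6-methoxy-4-methylbenzaldehyde | COc1cc(C)cc(F)c1C=O | intermediate
31 | 3-bromo-2-fluoro-6-methoxy-4-methylbenzaldehyde | COc1cc(C)c(Br)c(F)c1C=O | intermediate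
32 | carbon monoxide | [C-]#[O+] | starting material
33 | benzyl alcohol | OCc1ccccc1 | starting material
34 | benzyl 2-fluoro-3-formyl-4-methoxy-6-methylbenzoate | COc1cc(C)c(C(=O)OCc2ccccc2)c(F)c1C=O | intermediate
35 | benzyl 2-({(3S)-5,7-bis(benzyloxy)-6-methyl-1-oxo-3-[(triisopropylsilyl)oxy]-1,3-dihydroisobenzofuran-4-yl}oxy)-3-formyl-4-methoxy-6-methylbenzoate | COc1cc(C)c(C(=O)OCc2ccccc2)c(Oc2c(OCc3ccccc3)c(C)c(OCc3ccccc3)c3c2[C@H](O[Si](C(C)C)(C(C)C)C(C)C)OC3=O)c1C=O | intermediate
36 | 2-({(3S)-5,7-dihydroxy-6-methyl-1-oxo-3-[(triisopropylsilyl)oxy]-1,3-dihydroisobenzofuran-4-yl}oxy)-3-formyl-4-methoxy-6-methylbenzoic acid | COc1cc(C)c(C(=O)O)c(Oc2c(O)c(C)c(O)c3c2[C@H](O[Si](C(C)C)(C(C)C)C(C)C)OC3=O)c1C=O | intermediate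
37 | depsidone aldehyde (ring C closed; CHO at a6; b4 OH free; (S)-TIPS acetal in ring D) | COc1cc(C)c2c(c1C=O)Oc1c(c(C)c(O)c3c1[C@H](O[Si](C(C)C)(C(C)C)C(C)C)OC3=O)OC2=O | intermediate
38 | depsidone alcohol (39 with a TIPS group on the lactol oxygen; (S) at the acetal carbon) | COc1cc(C)c2c(c1CO)Oc1c(c(C)c(O)c3c1[C@H](O[Si](C(C)C)(C(C)C)C(C)C)OC3=O)OC2=O | intermediate
39 | target depsidone, (R)-lactol | COc1cc(C)c2c(c1CO)Oc1c(c(C)c(O)c3c1[C@H](O)OC3=O)OC2=O | target

## Step count and least certain steps

Total: 19 steps. Longest linear sequence: 16 steps (steps 1–11 and 15–19); the ring A branch is steps 12–14.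

Step 10 (key step). What may go wrong: migration of the aryl carbon in place of the carbinol carbon; hydroxide-induced C–C cleavage of the strained ketone; or opening of the product lactone by hydroperoxide, which would expel the hemiacetal oxygen and erase the stereocentre. Fallback, setting out from 8 and returning at 24: the oxygen insertion is given up and the lactol carbon is brought in at the aldehyde level, then resolved. Lithiation of 8 as in step 4 and quenching with 28 gives 3,5-bis(benzyloxy)-2-(methoxymethoxy)-4-methylbenzaldehyde F1. Bromination with 17 at the free position gives the 2-bromo aldehyde F2. Palladium-catalysed hydroxycarbonylation (Pd(OAc)2, Xantphos, CO, H2O, Et3N, DMF) gives the formyl acid, which closes to the racemic 3-hydroxyphthalide F3. Silylation with 15 and 2,6-lutidine gives the racemic silyl acetal F4, which is configurationally stable and is separated by preparative chromatography on a chiral stationary phase to give 24. The unwanted enantiomer can be desilylated back to the equilibrating F3 and recycled.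

Step 9. What may go wrong: proton transfer from the benzylic α-CH to the aryllithium (loss of configuration and debrominated amide), addition of the alkyllithium to the amide, or α-lithiation of a benzyl ether followed by Wittig rearrangement. Fallback, setting out from 16 and returning at 21: the ring is closed through a much less basic arylmagnesium reagent. Iodination of 16 with N-iodosuccinimide gives the aryl iodide F5. Iodine–magnesium exchange with i-PrMgCl·LiCl at −40 °C gives the arylmagnesium chloride F6, which on slow warming closes onto the Weinreb amide; acidic quench then gives 21.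

Step 15. What may go wrong: slow substitution between two di-ortho-substituted partners, and during the long exposure to base either silyl transfer from the acetal oxygen to the neighbouring phenoxide or attack of fluoride at silicon, both of which open ring D. Fallback, setting out from 21 and returning at 35: the ether is made before the oxygen insertion, when the carbon next to the phenoxide carries no leaving group. The MOM group of 21 is removed under the conditions of step 11 to give the phenolic benzocyclobutenone F7. SNAr with 34 under the conditions of step 15 gives the diaryl ether benzocyclobutenone F8. Oxidation with 22 as in step 10 then gives 35; the strained ketone should react well before the ring A aldehyde.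

Step 16. What may go wrong: over-reduction of the formyl group to CH2OH or CH3 during debenzylation. Fallback, setting out from 35 and returning at 38: the aldehyde is reduced first, so that no carbonyl is present during hydrogenation. NaBH4 in THF/EtOH at −20 °C gives the benzylic alcohol F9 (benzyl ester and ring D lactone are not reduced). Hydrogenolysis as in step 16 gives the hydroxymethyl seco acid F10. Carbodiimide lactonisation at high dilution, where the seven-membered phenol acylation should outrun intermolecular esterification of the primary alcohol, gives 38 directly.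

## Further compounds

F1 | step 10 | 3,5-bis(benzyloxy)-2-(methoxymethoxy)-4-methylbenzaldehyde | O=Cc1cc(OCc2ccccc2)c(C)c(OCc2ccccc2)c1OCOC
F2 | step 10 | 3,5-bis(benzyloxy)-2-bromo-6-(methoxymethoxy)-4-methylbenzaldehyde | O=Cc1c(Br)c(OCc2ccccc2)c(C)c(OCc2ccccc2)c1OCOC
F3 | step 10 | racemic 5,7-bis(benzyloxy)-3-hydroxy-4-(methoxymethoxy)-6-methylisobenzofuran-1(3H)-one | COCOc1c(OCc2ccccc2)c(C)c(OCc2ccccc2)c2c1C(O)OC2=O
F4 | step 10 | racemic 5,7-bis(benzyloxy)-4-(methoxymethoxy)-6-methyl-3-[(triisopropylsilyl)oxy]isobenzofuran-1(3H)-one | COCOc1c(OCc2ccccc2)c(C)c(OCc2ccccc2)c2c1C(O[Si](C(C)C)(C(C)C)C(C)C)OC2=O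
F5 | step 9 | (2S)-2-[3,5-bis(benzyloxy)-2-iodo-6-(methoxymethoxy)-4-methylphenyl]-N-methoxy-N-methyl-2-[(triisopropylsilyl)oxy]acetamide | CON(C)C(=O)[C@@H](O[Si](C(C)C)(C(C)C)C(C)C)c1c(I)c(OCc2ccccc2)c(C)c(OCc2ccccc2)c1OCOC
F6 | step 9 | arylmagnesium chloride from F5 (MgCl in place of I) | CON(C)C(=O)[C@@H](O[Si](C(C)C)(C(C)C)C(C)C)c1c([Mg]Cl)c(OCc2ccccc2)c(C)c(OCc2ccccc2)c1OCOC
F7 | step 15 | (8S)-3,5-bis(benzyloxy)-2-hydroxy-4-methyl-8-[(triisopropylsilyl)oxy]bicyclo[4.2.0]octa-1,3,5-trien-7-one | Oc1c(OCc2ccccc2)c(C)c(OCc2ccccc2)c2c1[C@H](O[Si](C(C)C)(C(C)C)C(C)C)C2=O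
F8 | step 15 | benzyl 2-({(8S)-3,5-bis(benzyloxy)-4-methyl-7-oxo-8-[(triisopropylsilyl)oxy]bicyclo[4.2.0]octa-1,3,5-trien-2-yl}oxy)-3-formyl-4-methoxy-6-methylbenzoate | COc1cc(C)c(C(=O)OCc2ccccc2)c(Oc2c(OCc3ccccc3)c(C)c(OCc3ccccc3)c3c2[C@H](O[Si](C(C)C)(C(C)C)C(C)C)C3=O)c1C=O
F9 | step 16 | benzyl 2-({(3S)-5,7-bis(benzyloxy)-6-methyl-1-oxo-3-[(triisopropylsilyl)oxy]-1,3-dihydroisobenzofuran-4-yl}oxy)-3-(hydroxymethyl)-4-methoxy-6-methylbenzoate | COc1cc(C)c(C(=O)OCc2ccccc2)c(Oc2c(OCc3ccccc3)c(C)c(OCc3ccccc3)c3c2[C@H](O[Si](C(C)C)(C(C)C)C(C)C)OC3=O)c1CO
F10 | step 16 | 2-({(3S)-5,7-dihydroxy-6-methyl-1-oxo-3-[(triisopropylsilyl)oxy]-1,3-dihydroisobenzofuran-4-yl}oxy)-3-(hydroxymethyl)-4-methoxy-6-methylbenzoic acid | COc1cc(C)c(C(=O)O)c(Oc2c(O)c(C)c(O)c3c2[C@H](O[Si](C(C)C)(C(C)C)C(C)C)OC3=O)c1CO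
A1 | alternative 1 | N,N-diethyl-2-formyl-6-hydroxy-3-(methoxymethoxy)-5-methyl-4-(propan-2-yloxy)benzamide | CCN(CC)C(=O)c1c(O)c(C)c(OC(C)C)c(OCOC)c1C=O
A2 | alternative 1 | 4-(methoxymethoxy)-2-methyl-3-(propan-2-yloxy)phenyl N,N-diethylcarbamate | CCN(CC)C(=O)Oc1ccc(OCOC)c(OC(C)C)c1C
A3 | alternative 2 | depsidone with CH2OAc on ring A and a racemic ethyl acetal in ring D | COc1cc(C)c2c(c1COC(C)=O)Oc1c(c(C)c(O)c3c1C(OCC)OC3=O)OC2=O
A4 | alternative 2 | 3-(acetoxymethyl)-2-[(3-ethoxy-7-hydroxy-6-methyl-1-oxo-1,3-dihydroisobenzofuran-4-yl)oxy]-4-methoxy-6-methylbenzoic acid (racemic) | COc1cc(C)c(C(=O)O)c(Oc2cc(C)c(O)c3c2C(OCC)OC3=O)c1COC(C)=O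
A5 | alternative 3 | ethyl 4-(benzyloxy)-2-[(tert-butyldimethylsilyl)oxy]-6-(diethoxymethyl)-5-hydroxy-3-methylbenzoate | CCOC(=O)c1c(O[Si](C)(C)C(C)(C)C)c(C)c(OCc2ccccc2)c(O)c1C(OCC)OCC
A6 | alternative 3 | 4-(benzyloxy)-2-[(tert-butyldimethylsilyl)oxy]-3-methylfuran | Cc1c(O[Si](C)(C)C(C)(C)C)occ1OCc1ccccc1
A7 | alternative 3 | ethyl 4,4-diethoxybut-2-ynoate | CCOC(=O)C#CC(OCC)OCC
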